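- L, the bis adduct, is the product wanted, and the next run must choose how much Z to charge for 4.0 h; D is the mono adduct on the way to it, and c is the starting concentration of X.

| flask | X | Z | remark | time |
|---|---|---|---|---|
| birch | 0.034 M | 2 equiv | run made earlier |  |
| oak | 0.075 M | 2 equiv | run made earlier |  |
| flask | 0.050 M | 2.00 equiv |  | 4.0 h |

| run | time / h | L / % | D / % |
|---|---|---|---|
| birch | 0.417 | 0.6 | 19.5 |
| birch | 0.667 | 0.6 | 27.6 |
| birch | 1.00 | 2.8 | 34.5 |
| birch | 2.00 | 6.9 | 44.5 |
| birch | 3.00 | 12.4 | 47.3 |
| birch | 5.00 | 22.2 | 47.8 |
| oak | 0.417 | 1.1 | 32.5 |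
| oak | 0.667 | 3.2 | 39.9 |
| oak | 1.00 | 6.2 | 45.2 |
| oak | 2.00 | 15.3 | 47.8 |
| oak | 3.00 | 23.8 | 44.8 |
| oak | 5.00 | 33.9 | 38.3 |

(readings scatter by 0.5 percentage points)

1. equivalents of Z to X, everything else as given, that leave most L at 4.0 h
2. the amount of L then, in percent of the X charged
3. the amount of L with the amounts as given

- a reading or a percentage of D counts all its forms, free or not

- From 2.00 h to 5.00 h in birch and from 1.00 h to 3.00 h in oak, D reads near 45.6% of the X charged while L climbs almost in a line, so over these stretches each D faces about the same fork every hour: go on to L or stay. Oak has left its stretch by 5.00 h, where D reads 38.3%.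
- That chance has a pseudo-first-order time constant: birch gives 8.94 h and oak 5.18 h, a power of c with exponent 0.690.
- The line of L starts late, after 0.647 h in birch and 0.295 h in oak, and lag times c is about equal in the two, so the flask should lag 0.442 h.
- For the flask, τ, the standing D divided by the hourly rise of L, comes to 6.85 h, and L = D(t − lag)/τ gives 23.7%.
- The flask's working time of 3.56 h is shorter than τ, so the decision is to charge more Z than 2.00 equiv; τ shortened where Z rose with X, which makes this a judgement, not a measurement.
- The forecast says 22.8% at the recipe, a little below the reckoning here, and 35% at 4 equiv, adding “The optimum is poorly defined, so this is a guess”.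
- The flask gives 23.8% at the recipe, and its best charge is 4.63 equiv, with 47.0% L.

    X + Z → D (k = 9.10 M⁻¹ h⁻¹)
    Z + D → L (k = 5.10 M⁻¹ h⁻¹)
    Z + L → J (k = 1.70 M⁻¹ h⁻¹)
    X + D ⇌ Q, settled at all times (K = 88.0 M⁻¹)

- Read from the flask itself between 2.00 h and 4.00 h, τ is 7.08 h. L in the flask stays at 23.8% in part because X holds D as Q and in part because the reading comes early: the run without that joining gives 37.1%, and the run read at 40.0 h gives 46.8%.
- For the neighbour flask at 0.030 M, τ lengthens to 9.74 h and the lag to 0.736 h, which gives 15.3% L; computed, that flask holds 16.1%.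

The readings were generated by integration with constants of no real substance; scatter was added.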